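**Retrosynthetic overview**

1. Target 28 ← 24: acetylation, BCl3 demethylation, (NH4)2Ce(NO3)6 oxidation of ring C and DDQ dehydrogenation (C6=C7) come last, on the tetracyclic trimethoxy lactone 24.
2. 24 ← 22: ring A is closed last through the C2–C3 bond. The cyclopropanone silyl ketal 22 (cyclopropane C19–C4–C3 fused to the δ-lactone) is opened by ZnCl2 to a C3 zinc homoenolate, which couples with C2 of the chloroethyl arm on C10.
3. Enabling feature: C3 is the β-carbon of the lactone carbonyl C19 and sits on the quaternary C4, so the unit C19(=O)–C4–C3 can be stored as a strained cyclopropane; the 19,20-lactone ring holds C3 and the C1–C2 arm 1,3-syn-diaxial.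
4. 22 ← 20 ← 11: C4 by convex-face cyclopropanation, C10 by anti alkylation, and C5 by an enamine-catalysed Michael addition of propanal to the alkylidene aryl lactone 11 (the only catalyst-set stereocentre).
5. 11 ← 6 + 7 (Diels–Alder, ring B) ← 1. Ring order: C (bought arene) → B → temporary aryl lactone → δ-lactone → temporary cyclopropane → A.

Key step: step 12

Assumption: atom labels follow abietane numbering (C18 = methyl on C4, C19 = lactone carbonyl, C20 = CH2O on C10), and the (R)-catalyst of step 6 is assumed to give the (5S) adduct; if the sense is opposite, its enantiomer is used.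

Step 1
Reactants: 1 1,3-dimethoxybenzene; 2 acetone
Product: 4 2-(2,6-dimethoxyphenyl)propan-2-ol, via 2,6-dimethoxyphenyllithium 3 (not isolated)
Conditions: n-BuLi, THF, 0 °C to rt; then 2, −78 °C to rt; H2O
Reagents that add atoms: none
Why: Directed ortho-metalation at the carbon flanked by both methoxy groups, then 1,2-addition of the aryllithium to acetone, should give the tertiary benzylic alcohol.

Step 2
Reactants: 4 2-(2,6-dimethoxyphenyl)propan-2-ol
Product: 5 1,3-dimethoxy-2-(propan-2-yl)benzene
Conditions: Et3SiH, CF3CO2H, CH2Cl2, 0 °C to rt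
Reagents that add atoms: none
Why: Ionisation of the tertiary benzylic alcohol and hydride transfer from the silane (ionic hydrogenation) should give the isopropyl arene.

Step 3
Reactants: 5 1,3-dimethoxy-2-(propan-2-yl)benzene
Product: 6 2-methoxy-3-(propan-2-yl)-1,4-benzoquinone
Conditions: H2O2 (30% aq.), MeReO3 (cat.), AcOH, 40 °C
Reagents that add atoms: hydrogen peroxide, OO
Why: Oxygen transfer from the rhenium peroxo complex to the position para to a methoxy group, then oxidation of the p-methoxyphenol with loss of methanol (arene-to-p-quinone oxidation), should give the quinone, and the mirror symmetry of 5 allows only one regioisomer.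

Step 4
Reactants: 6 2-methoxy-3-(propan-2-yl)-1,4-benzoquinone; 7 methyl (2E)-penta-2,4-dienoate
Product: 10 6-hydroxy-8-methoxy-7-(propan-2-yl)-4,5-dihydro-2H-naphtho[1,8-bc]furan-2-one (phenolic aryl lactone), via Diels–Alder adduct 8 (not isolated), via hydroquinone ester 9 (not isolated)
Conditions: PhMe, 90 °C; then TsOH·H2O (cat.), 110 °C
Reagents that add atoms: none
Why: Diels–Alder reaction in which the ester-bearing diene terminus (C10) should bond to the quinone carbon next to the carbonyl that the vinylogous methoxy group does not deactivate ("ortho" rule), then acid-catalysed enolisation to the hydroquinone, lactonisation of the C11 hydroxyl onto the ester and migration of the alkene into conjugation (C10=C5); the stereocentres of 8 are erased.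

Step 5
Reactants: 10 phenolic aryl lactone
Product: 11 6,8-dimethoxy-7-(propan-2-yl)-4,5-dihydro-2H-naphtho[1,8-bc]furan-2-one
Conditions: Me3SiCHN2, MeOH/PhMe, rt
Reagents that add atoms: (trimethylsilyl)diazomethane, C[Si](C)(C)C=[N+]=[N-]
Why: Diazomethane released in the flask methylates the C14 phenol under neutral conditions, which should avoid C-alkylation through the easily formed dienolate of the lactone.

Step 6
Reactants: 11 alkylidene aryl lactone; 12 propanal
Product: 13 2-[(3S)-6,8-dimethoxy-2-oxo-7-(propan-2-yl)-2a,3,4,5-tetrahydro-2H-naphtho[1,8-bc]furan-3-yl]propanal (5S; epimer mixture at C4 and C10)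
Conditions: (R)-2-[diphenyl(trimethylsilyloxy)methyl]pyrrolidine (cat.), PhCO2H (cat.), CHCl3, 0 °C
Reagents that add atoms: none
Why: Enamine catalysis (Michael addition of an aldehyde to a 3-alkylidene-benzofuranone-type acceptor): the (E)-enamine of propanal should attack the β-carbon C5 on the face left open by the diphenyl(silyloxy)methyl group, which sets C5, while C4 and C10 form as mixtures that later steps reset.

Step 7
Reactants: 13 Michael adduct; 14 1-chloro-2-iodoethane
Product: 15 2-[(2aR,3S)-2a-(2-chloroethyl)-6,8-dimethoxy-2-oxo-7-(propan-2-yl)-2a,3,4,5-tetrahydro-2H-naphtho[1,8-bc]furan-3-yl]propanal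
Conditions: Cs2CO3, DMF, 0 °C to rt
Reagents that add atoms: none
Why: C-Alkylation of the benzofuranone enolate at C10 by the iodide end of 14 should occur anti to the pseudo-axial side chain on the neighbouring C5 (1,2-induction), which sets the quaternary centre C10 with the chloroethyl arm trans to C4.

Step 8
Reactants: 15 alkylated aldehyde
Product: 16 (1R,2S)-1-(2-chloroethyl)-1-(hydroxymethyl)-2-(1-hydroxypropan-2-yl)-5,7-dimethoxy-6-(propan-2-yl)-1,2,3,4-tetrahydronaphthalen-8-ol (triol)
Conditions: i-Bu2AlH, CH2Cl2, −78 to 0 °C; aq. potassium sodium tartrate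
Reagents that add atoms: none
Why: i-Bu2AlH should reduce the aldehyde and the aryl lactone to the primary alcohols, and the weakly nucleophilic aluminium alkoxides should not displace the chloride.

Step 9
Reactants: 16 triol
Product: 17 [(1R,2S)-1-(2-chloroethyl)-2-(1-hydroxypropan-2-yl)-5,7,8-trimethoxy-6-(propan-2-yl)-1,2,3,4-tetrahydronaphthalen-1-yl]methanol (diol)
Conditions: Me3SiCHN2, MeOH/PhMe, rt
Reagents that add atoms: (trimethylsilyl)diazomethane, C[Si](C)(C)C=[N+]=[N-]
Why: Only the phenol is acidic enough to protonate diazomethane, so it should be methylated selectively and without a phenoxide that could close a chroman onto the chloroethyl arm.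

Step 10
Reactants: 17 diol
Product: 20 cis-fused δ-lactone (C19 carbonyl; 5S,10R; C4 epimer mixture), via hydroxy aldehyde 18 (not isolated), via lactol 19 (not isolated)
Conditions: TEMPO (cat.), PhI(OAc)2, CH2Cl2, rt
Reagents that add atoms: none
Why: Oxoammonium oxidation should take the less hindered C19 alcohol to the aldehyde, which closes to the lactol with the neopentyl C20 alcohol and is oxidised on to the lactone (oxidative lactonisation of a 1,5-diol); the cis relation of C4 and C20 from step 7 allows the ring.

Step 11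
Reactants: 20 δ-lactone
Product: 22 cyclopropanone silyl ketal (C19 bears OSiMe3 and the ring oxygen; C3H2 bridges C19 and C4 on the face of the chloroethyl arm), via silyl ketene acetal 21 (not isolated)
Conditions: LiN(i-Pr)2, Me3SiCl, THF, −78 °C; solvent switch to hexane, filtration; then Et2Zn, CH2I2, CH2Cl2, 0 °C
Reagents that add atoms: chlorotrimethylsilane, C[Si](C)(C)Cl; diiodomethane, ICI
Why: In-situ trapping of the lactone enolate as the ketene silyl acetal and Furukawa-type Simmons–Smith cyclopropanation (the Nakamura–Kuwajima route to 1-alkoxy-1-siloxycyclopropanes) should deliver CH2 (C3) to the convex face of the cis-fused bicycle, anti to ring B and syn to the chloroethyl arm, which sets C4 and C19.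

Step 12
Reactants: 22 cyclopropanone silyl ketal
Product: 24 (4S,5R,10R)-11,12,14-trimethoxyabieta-8,11,13-trien-19,20-olide, via zinc homoenolate 23 (not isolated)
Conditions: ZnCl2, Et2O, rt; then Pd2(dba)3 (cat.), PCyp3 (cat.), N-methylimidazole, NaI (cat.), THF/NMP, 80 °C, high dilution
Reagents that add atoms: none
Why: Proposed new method: ZnCl2 should cleave the less substituted C19–C3 bond of the cyclopropanone silyl ketal (electrophilic ring opening driven by release of ring strain and formation of the lactone C=O) to give the primary alkylzinc chloride 23, which cannot β-eliminate because C4 is quaternary, while the C2–Cl bond stays untouched; zerovalent palladium with PCyp3 then inserts into the C2–halogen bond (iodide formed in situ), transmetalation gives a seven-membered dialkylpalladacycle and C(sp3)–C(sp3) reductive elimination forms C2–C3. The closest known reaction types are the Nakamura–Kuwajima formation of zinc ester homoenolates from 1-alkoxy-1-siloxycyclopropanes and the alkyl–alkyl Negishi coupling of primary alkyl halides with alkylzinc halides (Pd/PCyp3), which have not been joined in one molecule. Ring A closes as a six-membered ring (formally 6-exo-tet at C2) and thereby completes the 3-oxabicyclo[3.3.1]nonan-2-one; the cyclopropane is the only ring that opens. No new stereocentre is formed (C2 and C3 are CH2), and C4, C5 and C10 are carried over because no bond to them is broken. The step needs metalation at C3 in the presence of an alkyl halide, secured by making the organozinc from the strained ring and not from a halide, and cyclisation over intermolecular coupling, secured by the lactone ring that holds C3 and the C1–C2 arm syn-diaxial and by dilution.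

Step 13
Reactants: 24 tetracyclic trimethoxy lactone
Product: 25 (4S,5R,10R)-11,12,14-trimethoxyabieta-6,8,11,13-tetraen-19,20-olide
Conditions: DDQ, 1,4-dioxane (dry), 80 °C
Reagents that add atoms: none
Why: Hydride abstraction by DDQ from the benzylic C7, whose cation is stabilised by the ortho and para methoxy groups, and loss of H6 should give the styrene-type C6=C7 alkene; the quaternary C10 prevents aromatisation of ring B.

Step 14
Reactants: 25 dehydro lactone
Product: 26 (4S,5R,10R)-12-methoxy-11,14-dioxoabieta-6,8,12-trien-19,20-olide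
Conditions: (NH4)2Ce(NO3)6, MeCN/H2O, 0 °C
Reagents that add atoms: water, O
Why: Oxidative demethylation of the para-related C11 and C14 methoxy groups by tetravalent cerium should give the p-quinone and leave the C12 methoxy group as a vinylogous ester.

Step 15
Reactants: 26 methoxyquinone
Product: 27 (4S,5R,10R)-12-hydroxy-11,14-dioxoabieta-6,8,12-trien-19,20-olide
Conditions: BCl3, CH2Cl2, −78 to 0 °C; H2O
Reagents that add atoms: none
Why: BCl3 chelated by the C11 carbonyl should cleave the neighbouring vinylogous methyl ester selectively (demethylation ortho to a carbonyl), and the hindered lactone should survive the cold conditions.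

Step 16
Reactants: 27 hydroxyquinone
Product: 28 (4S,5R,10R)-12-acetoxy-11,14-dioxoabieta-6,8,12-trien-19,20-olide (target)
Conditions: Ac2O, pyridine, DMAP (cat.), CH2Cl2, rt
Reagents that add atoms: acetic anhydride, CC(=O)OC(C)=O
Why: DMAP-catalysed O-acylation of the acidic hydroxyquinone should give the enol acetate of the target.

**Compound list**

1 | 1,3-dimethoxybenzene | COc1cccc(OC)c1 | starting material
2 | acetone | CC(C)=O | starting material
3 | 2,6-dimethoxyphenyllithium | [Li]c1c(OC)cccc1OC | intermediate
4 | 2-(2,6-dimethoxyphenyl)propan-2-ol | COc1cccc(OC)c1C(C)(C)O | intermediate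
5 | 1,3-dimethoxy-2-(propan-2-yl)benzene | COc1cccc(OC)c1C(C)C | intermediate
6 | 2-methoxy-3-(propan-2-yl)-1,4-benzoquinone | COC1=C(C(C)C)C(=O)C=CC1=O | intermediate
7 | methyl (2E)-penta-2,4-dienoate | COC(=O)/C=C/C=C | starting material
8 | endo Diels–Alder adduct, methyl 7-methoxy-5,8-dioxo-6-(propan-2-yl)-1,4,4a,5,8,8a-hexahydronaphthalene-1-carboxylate (racemic, ring hydrogens all cis, one enantiomer drawn) | COC(=O)[C@H]1C=CC[C@@H]2[C@H]1C(=O)C(OC)=C(C(C)C)C2=O | intermediate
9 | methyl 5,8-dihydroxy-7-methoxy-6-(propan-2-yl)-1,4-dihydronaphthalene-1-carboxylate (racemic) | COC(=O)C1C=CCc2c(O)c(C(C)C)c(OC)c(O)c12 | intermediate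
10 | 6-hydroxy-8-methoxy-7-(propan-2-yl)-4,5-dihydro-2H-naphtho[1,8-bc]furan-2-one | O=C1Oc2c(OC)c(C(C)C)c(O)c3c2C1=CCC3 | intermediate
11 | 6,8-dimethoxy-7-(propan-2-yl)-4,5-dihydro-2H-naphtho[1,8-bc]furan-2-one | O=C1Oc2c(OC)c(C(C)C)c(OC)c3c2C1=CCC3 | intermediate
12 | propanal | CCC=O | starting material
13 | Michael adduct, 2-[(3S)-6,8-dimethoxy-2-oxo-7-(propan-2-yl)-2a,3,4,5-tetrahydro-2H-naphtho[1,8-bc]furan-3-yl]propanal (C4 and C10 epimer mixture) | CC(C=O)[C@@H]1CCc2c(OC)c(C(C)C)c(OC)c3OC(=O)C1c23 | intermediate
14 | 1-chloro-2-iodoethane | ClCCI | starting material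
15 | 2-[(2aR,3S)-2a-(2-chloroethyl)-6,8-dimethoxy-2-oxo-7-(propan-2-yl)-2a,3,4,5-tetrahydro-2H-naphtho[1,8-bc]furan-3-yl]propanal (C4 epimer mixture) | CC(C=O)[C@@H]1CCc2c(OC)c(C(C)C)c(OC)c3OC(=O)[C@@]1(CCCl)c23 | intermediate
16 | triol, (1R,2S)-1-(2-chloroethyl)-1-(hydroxymethyl)-2-(1-hydroxypropan-2-yl)-5,7-dimethoxy-6-(propan-2-yl)-1,2,3,4-tetrahydronaphthalen-8-ol | COc1c(C(C)C)c(OC)c2c(c1O)[C@@](CO)(CCCl)[C@H](C(C)CO)CC2 | intermediate
17 | diol, [(1R,2S)-1-(2-chloroethyl)-2-(1-hydroxypropan-2-yl)-5,7,8-trimethoxy-6-(propan-2-yl)-1,2,3,4-tetrahydronaphthalen-1-yl]methanol | COc1c(C(C)C)c(OC)c2c(c1OC)[C@@](CO)(CCCl)[C@H](C(C)CO)CC2 | intermediate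
18 | hydroxy aldehyde (C19 aldehyde, C20 alcohol) | COc1c(C(C)C)c(OC)c2c(c1OC)[C@@](CO)(CCCl)[C@H](C(C)C=O)CC2 | intermediate
19 | lactol (C19 hemiacetal with O–C20) | COc1c(C(C)C)c(OC)c2c(c1OC)[C@]1(CCCl)COC(O)C(C)[C@@H]1CC2 | intermediate
20 | cis-fused δ-lactone (C19(=O)–O–C20, fused to ring B at C5–C10; C4 bears H and CH3; C10 bears CH2CH2Cl; 5S,10R) | COc1c(C(C)C)c(OC)c2c(c1OC)[C@]1(CCCl)COC(=O)C(C)[C@@H]1CC2 | intermediate
21 | O-trimethylsilyl ketene acetal of 20 (C4=C19) | COc1c(C(C)C)c(OC)c2c(c1OC)[C@]1(CCCl)COC(O[Si](C)(C)C)=C(C)[C@@H]1CC2 | intermediate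
22 | cyclopropanone silyl ketal (cyclopropane C19–C4–C3, C3 cis to the chloroethyl arm and to H5) | COc1c(C(C)C)c(OC)c2c(c1OC)[C@]1(CCCl)CO[C@@]3(O[Si](C)(C)C)C[C@@]3(C)[C@@H]1CC2 | intermediate
23 | zinc homoenolate (δ-lactone with C3H2–ZnCl on quaternary C4) | COc1c(C(C)C)c(OC)c2c(c1OC)[C@]1(CCCl)COC(=O)[C@@](C)(C[Zn]Cl)[C@@H]1CC2 | intermediate
24 | (4S,5R,10R)-11,12,14-trimethoxyabieta-8,11,13-trien-19,20-olide | COc1c(C(C)C)c(OC)c2c(c1OC)[C@]13CCC[C@](C)(C(=O)OC1)[C@@H]3CC2 | intermediate
25 | (4S,5R,10R)-11,12,14-trimethoxyabieta-6,8,11,13-tetraen-19,20-olide | COc1c(C(C)C)c(OC)c2c(c1OC)[C@]13CCC[C@](C)(C(=O)OC1)[C@@H]3C=C2 | intermediate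
26 | (4S,5R,10R)-12-methoxy-11,14-dioxoabieta-6,8,12-trien-19,20-olide | COC1=C(C(C)C)C(=O)C2=C(C1=O)[C@]13CCC[C@](C)(C(=O)OC1)[C@@H]3C=C2 | intermediate
27 | (4S,5R,10R)-12-hydroxy-11,14-dioxoabieta-6,8,12-trien-19,20-olide | OC1=C(C(C)C)C(=O)C2=C(C1=O)[C@]13CCC[C@](C)(C(=O)OC1)[C@@H]3C=C2 | intermediate
28 | (4S,5R,10R)-12-acetoxy-11,14-dioxoabieta-6,8,12-trien-19,20-olide | CC(=O)OC1=C(C(C)C)C(=O)C2=C(C1=O)[C@]13CCC[C@](C)(C(=O)OC1)[C@@H]3C=C2 | target

Total step count: 16. Longest linear sequence: 16 steps (from 1).

**Three steps most likely to fail**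

1. Step 12 (Proposed new method). What may go wrong: protonation of the zinc homoenolate, β-hydride elimination of the alkylpalladium formed at C2 before transmetalation, or intermolecular coupling. The fallback uses known chemistry and makes the same C2–C3 bond by ring-closing metathesis. It sets out from 20 and comes back at 24. Kornblum oxidation (NaI, NaHCO3, DMSO, 110 °C) should give the aldehyde lactone F1, and methylenation with Ph3P=CH2 the allyl lactone F2. Palladium-catalysed α-vinylation of its lithium enolate (LiN(SiMe3)2, Pd(dba)2, P(t-Bu)3, vinyl bromide, PhMe) should give the α-vinyl lactone F3, with the vinyl group on the convex face as in step 11. Ring-closing metathesis with the second-generation Grubbs catalyst (H2IMes)(PCy3)Cl2Ru=CHPh should give the ring-A alkene F4, and hydrogenation (H2, Pd on carbon, EtOAc) gives 24.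

2. Step 6. What may go wrong: self-condensation of 11 through its dienolate, acylation of the amine catalyst by the aryl lactone, or poor face selection at C5. The fallback replaces enamine catalysis by hydrogen-bond/base catalysis with a malonate. It sets out from 11 and comes back at 16. Dimethyl methylmalonate with a quinine- or quinidine-derived bifunctional thiourea (whichever pseudoenantiomer leads to the drawn C5 configuration) should give the malonate adduct F5, and alkylation with 14 (Cs2CO3, DMF) the alkylated malonate F6. Krapcho dealkoxycarbonylation (LiCl, wet DMSO, 130 °C) should give the monoester F7, and i-Bu2AlH reduction of the ester and the aryl lactone gives 16.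

3. Step 13. What may go wrong: hydride abstraction at the isopropyl methine, over-oxidation of the electron-rich ring C, or capture of the benzylic cation by traces of water. The fallback is the classical oxidation–reduction–elimination at C7. It sets out from 24 and comes back at 25. Benzylic oxidation (CrO3, AcOH) should give the 7-ketone F8, NaBH4 the 7-alcohol F9, and acid-catalysed dehydration (TsOH, PhH, 80 °C) gives 25.

**Further compounds**

F1 | step 12 | aldehyde lactone (20 with C10–CH2–CHO in place of the chloroethyl arm) | COc1c(C(C)C)c(OC)c2c(c1OC)[C@]1(CC=O)COC(=O)C(C)[C@@H]1CC2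
F2 | step 12 | allyl lactone (C10–CH2–CH=CH2) | COc1c(C(C)C)c(OC)c2c(c1OC)[C@]1(CC=C)COC(=O)C(C)[C@@H]1CC2
F3 | step 12 | α-vinyl lactone (C4 bears CH3 and CH=CH2) | COc1c(C(C)C)c(OC)c2c(c1OC)[C@]1(CC=C)COC(=O)[C@@](C)(C=C)[C@@H]1CC2
F4 | step 12 | ring-A alkene, 11,12,14-trimethoxyabieta-2,8,11,13-tetraen-19,20-olide | COc1c(C(C)C)c(OC)c2c(c1OC)[C@]13CC=C[C@](C)(C(=O)OC1)[C@@H]3CC2
F5 | step 6 | malonate adduct (C5–C(CH3)(CO2CH3)2; C10 epimer mixture) | COC(=O)C(C)(C(=O)OC)[C@@H]1CCc2c(OC)c(C(C)C)c(OC)c3OC(=O)C1c23
F6 | step 6 | alkylated malonate (C10 bears CH2CH2Cl) | COC(=O)C(C)(C(=O)OC)[C@@H]1CCc2c(OC)c(C(C)C)c(OC)c3OC(=O)[C@@]1(CCCl)c23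
F7 | step 6 | monoester (C5–CH(CH3)CO2CH3; C4 epimer mixture) | COC(=O)C(C)[C@@H]1CCc2c(OC)c(C(C)C)c(OC)c3OC(=O)[C@@]1(CCCl)c23
F8 | step 13 | 7-ketone, 11,12,14-trimethoxy-7-oxoabieta-8,11,13-trien-19,20-olide | COc1c(C(C)C)c(OC)c2c(c1OC)[C@]13CCC[C@](C)(C(=O)OC1)[C@@H]3CC2=O
F9 | step 13 | 7-alcohol, 7-hydroxy-11,12,14-trimethoxyabieta-8,11,13-trien-19,20-olide (C7 epimer mixture) | COc1c(C(C)C)c(OC)c2c(c1OC)[C@]13CCC[C@](C)(C(=O)OC1)[C@@H]3CC2O
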